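Ring C of the flavanone (O1–C2–C3–C4, fused to ring A through C4a/C8a) is cut across O1–C2 and C3–C4. This works because O1, C8a, C4a and C4 are the four atoms of a salicylaldehyde heterodiene, while C3 and C2, the latter carrying ring B, are the two alkene carbons of an electron-rich styrene. A confined chiral Brønsted acid should join the two in a single oxa-[4+2] annulation that closes the pyran ring, makes both bonds and fixes C2 as S. The precursor is an unprotected ortho-hydroxybenzaldehyde with three methoxy groups, made in one formylation; a mild oxidation of the C4 carbinol then gives the target.

Key step: step 2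

Assumption: the sense of induction of the chiral acid in step 2 cannot be assigned in advance, so the catalyst antipode that delivers 2S is taken to be found by screening both BINOL series; the 2,4-cis carbinol is drawn, although either C4 epimer would serve because C4 becomes the ketone.

Step 1
Reactants: 1 3,4,5-trimethoxyphenol
Product: 3 6-hydroxy-2,3,4-trimethoxybenzaldehyde, via salicyl alcohol magnesium chelate 2 (not isolated)
Conditions: MgCl2, Et3N, (CH2O)n, MeCN, reflux; then aq. HCl
Reagents that add atoms: paraformaldehyde (as formaldehyde), C=O
Why: Casnati–Skattebøl ortho-formylation, in which the magnesium phenoxide of 1 chelates formaldehyde and delivers it to the ortho carbon to give salicyl alkoxide 2, which a second formaldehyde oxidises by Oppenauer-type hydride transfer (giving methanol); the two free ring positions of 1 are equivalent, so only one regioisomer can arise, and the first formyl group deactivates the ring toward a second.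

Step 2
Reactants: 3 6-hydroxy-2,3,4-trimethoxybenzaldehyde; 4 3,4-dimethoxystyrene
Product: 5 (2S,4S)-2-(3,4-dimethoxyphenyl)-5,6,7-trimethoxychroman-4-ol
Conditions: confined chiral imidodiphosphorimidate Brønsted acid (BINOL-derived, N-triflyl, 3,3'-diaryl; 2–5 mol%), 3 (1.3 equiv), slow addition of 4 (freshly filtered through basic alumina), dry CHCl3, −50 °C; Et3N quench at −50 °C
Reagents that add atoms: none
Why: Proposed new method: the confined, strongly acidic imidodiphosphorimidate should protonate the formyl oxygen of 3 to a hydroxy-substituted o-quinone-methide-type carboxonium ion held in a contact ion pair, whereupon the terminal CH2 of 4 adds to the formyl carbon (C3–C4) in an asynchronous inverse-electron-demand oxa-[4+2] in which positive charge builds on the 3,4-dimethoxybenzylic carbon before the phenol oxygen closes O1–C2 and hands the proton back to the catalyst. The closest known reaction types are racemic acid-promoted annulations of salicylaldehydes or their acetals with styrenes to 4-oxygenated 2-arylchromans, chiral-phosphoric-acid-catalysed [4+2] cycloadditions of o-quinone methides generated in situ, and confined-acid-catalysed asymmetric Prins reactions of aldehydes with styrenes; the enantioselective intermolecular union of a free salicylaldehyde with a simple styrene is the untested part. The pyran ring closes in hetero-Diels–Alder fashion (heterodiene O1–C8a–C4a–C4 plus dienophile C3=C2), its last bond arising from six-membered collapse of the phenol oxygen onto the benzylic cationic carbon, and every atom of 3 and 4 ends up in 5. C2 is set under catalyst control, since the chiral anion, hydrogen-bonded to the carboxonium OH and the phenol OH inside its pocket, leaves one face of the developing benzylic centre open to O1, while C4 follows from the endo-type approach that places aryl and OH cis and is erased in step 3. Regiochemistry (aryl on C2) is secured by the nucleophilic styrene terminus and the para-methoxy-stabilised benzylic cation, chemoselectivity over styrene oligomerisation by slow addition of 4 to an excess of 3, whose donor-rich carbonyl is the most basic site present and keeps the acid engaged, and configurational integrity by the low temperature and cold amine quench, which suppress re-ionisation at C4 or C2; no uncatalysed background is expected because the neutral aldehyde does not react with 4 at −50 °C.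

Step 3
Reactants: 5 (2S,4S)-2-(3,4-dimethoxyphenyl)-5,6,7-trimethoxychroman-4-ol
Product: 6 (2S)-5,6,7,3',4'-pentamethoxyflavanone, i.e. (2S)-2-(3,4-dimethoxyphenyl)-5,6,7-trimethoxychroman-4-one
Conditions: Dess–Martin periodinane, pyridine, CH2Cl2, 0 °C to rt
Reagents that add atoms: none
Why: Dess–Martin oxidation (ligand exchange of the C4 hydroxyl onto iodine(V), then loss of the carbinol hydrogen) should turn the secondary benzylic alcohol into the aryl ketone under pyridine-buffered, near-neutral conditions that neither ionise the acid-labile C4–O bond nor open the flavanone by retro-oxa-Michael reaction, so the C2 stereocentre set in step 2 is carried through unchanged while the C4 stereocentre is removed.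

Compound list
1 | 3,4,5-trimethoxyphenol | COc1cc(O)cc(OC)c1OC | starting material
2 | 2-(hydroxymethyl)-3,4,5-trimethoxyphenol, present in the flask as its magnesium chelate (drawn as the free diol) | OCc1c(O)cc(OC)c(OC)c1OC | intermediate
3 | 6-hydroxy-2,3,4-trimethoxybenzaldehyde | O=Cc1c(O)cc(OC)c(OC)c1OC | intermediate
4 | 3,4-dimethoxystyrene | C=Cc1ccc(OC)c(OC)c1 | starting material
5 | (2S,4S)-2-(3,4-dimethoxyphenyl)-5,6,7-trimethoxychroman-4-ol (2,4-cis) | COc1ccc([C@@H]2C[C@H](O)c3c(cc(OC)c(OC)c3OC)O2)cc1OC | intermediate
6 | (2S)-5,6,7,3',4'-pentamethoxyflavanone | COc1ccc([C@@H]2CC(=O)c3c(cc(OC)c(OC)c3OC)O2)cc1OC | target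

Total step count: 3
Longest linear sequence: 3 steps (1 → 3 → 5 → 6)

Steps most likely to fail

1. Step 2 (Proposed new method). Several processes could defeat it:
- insufficient or wrong-sense enantiofacial discrimination at C2;
- cationic oligomerisation of the styrene outrunning the cross-annulation;
- acid-triggered re-ionisation of the product at C4, with loss of water towards the flav-3-ene;
- re-ionisation at C2, with racemisation by reversible ring opening.

Fallback with known chemistry, setting out from phenol 1 and returning to the route at flavanone 6:
- Friedel–Crafts C-acetylation of 1 (AcOH, BF3·OEt2, heat) should give 1-(6-hydroxy-2,3,4-trimethoxyphenyl)ethan-1-one F1.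
- Condensation of F1 with N,N-dimethylformamide dimethyl acetal should give the enaminone (E)-3-(dimethylamino)-1-(6-hydroxy-2,3,4-trimethoxyphenyl)prop-2-en-1-one F2.
- Acid (HCl, CH2Cl2) should cyclise F2 with loss of dimethylamine to 5,6,7-trimethoxy-4H-chromen-4-one F3.
- A rhodium(I)/chiral diene-catalysed asymmetric conjugate addition of (3,4-dimethoxyphenyl)boronic acid to F3 (Hayashi–Miyaura type) should install ring B at C2 under ligand control and give 6 directly, with the ligand antipode chosen for 2S.

2. Step 3. The acetic acid released could ionise the electron-rich C4 carbinol and dehydrate it. Dehydrogenation across C2–C3 towards the flavone is possible. Ring opening by retro-oxa-Michael reaction during work-up could erode C2. The fallback sets out from 5 and returns at 6. It replaces the homogeneous hypervalent-iodine oxidation by a heterogeneous, acid-free surface oxidation with activated MnO2 in CH2Cl2 at room temperature, which is selective for benzylic carbinols and is removed by filtration without aqueous base. No new compound is made on the way (F0).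

3. Step 1. A second formylation at the remaining ortho position, phenol–formaldehyde condensation to diarylmethanes, or incomplete hydride transfer that stalls at the salicyl alcohol stage could lower the throughput. The fallback sets out from 1 and returns at 3. Vilsmeier–Haack formylation (POCl3, DMF, 0 °C to rt) should give, by electrophilic substitution with the chloroiminium ion, N-[(6-hydroxy-2,3,4-trimethoxyphenyl)methylidene]-N-methylmethanaminium chloride F4. Hydrolysis of F4 with aqueous sodium acetate should release aldehyde 3.

Further compounds
F1 | step 2 | 1-(6-hydroxy-2,3,4-trimethoxyphenyl)ethan-1-one | CC(=O)c1c(O)cc(OC)c(OC)c1OC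
F2 | step 2 | (E)-3-(dimethylamino)-1-(6-hydroxy-2,3,4-trimethoxyphenyl)prop-2-en-1-one | CN(C)/C=C/C(=O)c1c(O)cc(OC)c(OC)c1OC
F3 | step 2 | 5,6,7-trimethoxy-4H-chromen-4-one | O=c1ccoc2cc(OC)c(OC)c(OC)c12
F0 | step 3 | none | none
F4 | step 1 | N-[(6-hydroxy-2,3,4-trimethoxyphenyl)methylidene]-N-methylmethanaminium chloride | C[N+](C)=Cc1c(O)cc(OC)c(OC)c1OC.[Cl-]
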